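**Strategy.** Everything rests on taking ring B apart into a four-carbon vinylketene and a two-carbon methoxyalkyne. Ring B is a resorcinol monomethyl ether: C2' (OMe) is flanked by C1', the carbon bonded to furan C2, and by prenyl-bearing C3', with oxygen again at C4' and C6'. Heating a 2-prenyl-3-silyloxycyclobutenone with a 2-(methoxyethynyl)benzofuran should forge C6'–C1', C2'–C3' and C5'–C6' in one operation, close ring B and deliver its three oxygens already differentiated (free C6' OH, C2' OMe, C4' OSi). The alkyne precursor is a silyl-protected 3-methylbenzofuran carrying the ynol ether at C2; fluoride then completes the synthesis.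

Key step: step 8

Remark: 3-chloro-7-hydroxy-4-methylcoumarin (1) is assumed purchasable and is used so that no halogenation of a free phenol is needed; the target is achiral, and the stereocentres of 15 and 20 are racemic and transient.

**Step 1**
Reactants: 1 3-chloro-7-hydroxy-4-methylcoumarin
Product: 3 6-hydroxy-3-methylbenzofuran-2-carboxylic acid, via sodium (E)-2-chloro-3-(2,4-dihydroxyphenyl)but-2-enoate 2 (not isolated)
Conditions: NaOH (2 M aq), reflux, N2; then HCl (aq) to pH 2, 0 °C
Reagents that add atoms: sodium hydroxide, [Na+].[OH-]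
Why: Perkin rearrangement (coumarin-to-benzofuran ring contraction), in which hydroxide opens the lactone and the freed phenoxide displaces the vinylic chloride by addition–elimination to close the furan, as is standard for 3-halo-4-methylcoumarins.

**Step 2**
Reactants: 3 6-hydroxy-3-methylbenzofuran-2-carboxylic acid
Product: 5 3-methyl-6-(triisopropylsilyloxy)benzofuran-2-carboxylic acid, via triisopropylsilyl 3-methyl-6-(triisopropylsilyloxy)benzofuran-2-carboxylate 4 (not isolated)
Conditions: TIPSCl (2.3 equiv), imidazole, DMF, rt; then THF/H2O/AcOH (4:1:1), rt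
Reagents that add atoms: triisopropylsilyl chloride, CC(C)[Si](Cl)(C(C)C)C(C)C
Why: Exhaustive O-silylation followed by selective hydrolysis of the silyl ester, which is far more labile than the hindered aryl silyl ether, should leave only the phenol protected.

**Step 3**
Reactants: 5 3-methyl-6-(triisopropylsilyloxy)benzofuran-2-carboxylic acid
Product: 6 2-iodo-3-methyl-6-(triisopropylsilyloxy)benzofuran
Conditions: I2 (2.5 equiv), K3PO4 (1 equiv), MeCN, 100 °C, sealed tube, dark
Reagents that add atoms: iodine, II
Why: Metal-free decarboxylative iodination (a Hunsdiecker-type ipso-substitution), in which the potassium carboxylate on the electron-rich C2 of the 3-alkylbenzofuran takes up iodine at the carboxyl-bearing carbon as CO2 leaves, while unactivated iodine should not attack the silyloxy-substituted benzene ring.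

**Step 4**
Reactants: 6 2-iodo-3-methyl-6-(triisopropylsilyloxy)benzofuran; 7 2-chloro-1,1-dimethoxyethane
Product: 10 2-(methoxyethynyl)-3-methyl-6-(triisopropylsilyloxy)benzofuran, via lithium methoxyacetylide 8 (not isolated), via methoxyethynylzinc chloride 9 (not isolated)
Conditions: 7 (2 equiv), LiNEt2 (3 equiv per 7, from Et2NH and n-BuLi), THF, 0 °C → rt; ZnCl2 (2.2 equiv per 7, THF), 0 °C; then 6, Pd(PPh3)4 (5 mol%), THF, rt; chromatography on Et3N-deactivated silica
Reagents that add atoms: none
Why: Two eliminations and one deprotonation of the chloroacetal by the lithium amide give the lithium alkoxyacetylide, and its zinc derivative couples with the 2-iodobenzofuran in a Negishi reaction at room temperature, conditions under which the aryl silyl ether and the ynol ether product should persist.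

**Step 5**
Reactants: 11 5-methylhex-4-enoic acid; 12 ethoxyacetylene
Product: 15 racemic 3-ethoxy-4-(3-methylbut-2-enyl)cyclobut-2-en-1-one, via 5-methylhex-4-enoyl chloride 13 (not isolated), via 5-methylhexa-1,4-dien-1-one 14 (not isolated)
Conditions: (COCl)2, DMF (cat.), CH2Cl2, 0 °C → rt; evaporation; then slow addition of crude 13 to 12 (2 equiv, hexane solution), Et3N, Et2O, 0 °C → rt
Reagents that add atoms: none
Why: Dehydrochlorination of the acid chloride gives the monoalkylketene, which the electron-rich alkyne traps in a ketene–alkyne [2+2] cycloaddition with the ketene carbonyl carbon bonding to the unsubstituted alkyne carbon; the new stereocentre at C4 forms as a racemate and is removed in step 6.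

**Step 6**
Reactants: 15 racemic 3-ethoxy-4-(3-methylbut-2-enyl)cyclobut-2-en-1-one
Product: 17 3-hydroxy-2-(3-methylbut-2-enyl)cyclobut-2-en-1-one, via 2-(3-methylbut-2-enyl)cyclobutane-1,3-dione 16 (not isolated)
Conditions: HCl (1 M aq), THF, 0 °C → rt
Reagents that add atoms: water, O
Why: Acid hydrolysis of the vinylogous ester gives the 1,3-dione, which should settle as its more substituted enol, so that the prenyl group ends on C2 of the enone and the stereocentre is erased.

**Step 7**
Reactants: 17 3-hydroxy-2-(3-methylbut-2-enyl)cyclobut-2-en-1-one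
Product: 18 2-(3-methylbut-2-enyl)-3-(triisopropylsilyloxy)cyclobut-2-en-1-one
Conditions: TIPSCl, Et3N, DMAP (cat.), CH2Cl2, 0 °C → rt; non-aqueous work-up (pentane, filtration), used promptly
Reagents that add atoms: triisopropylsilyl chloride, CC(C)[Si](Cl)(C(C)C)C(C)C
Why: O-silylation of a vinylogous acid, as practised on 2-alkylcycloalkane-1,3-diones, should give the vinylogous silyl ester at the enol oxygen already in place.

**Step 8**
Reactants: 10 2-(methoxyethynyl)-3-methyl-6-(triisopropylsilyloxy)benzofuran; 18 2-(3-methylbut-2-enyl)-3-(triisopropylsilyloxy)cyclobut-2-en-1-one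
Product: 23 3-methoxy-4-(3-methylbut-2-enyl)-2-[3-methyl-6-(triisopropylsilyloxy)benzofuran-2-yl]-5-(triisopropylsilyloxy)phenol, via vinylketene 19 (not isolated), via cyclobutenone cycloadduct 20 (not isolated), via dienylketene 21 (not isolated), via cyclohexadienone 22 (not isolated)
Conditions: 18 (1.3 equiv), PhMe (degassed), 110 °C, sealed tube, Ar
Reagents that add atoms: none
Why: Thermal Danheiser benzannulation: conrotatory 4π ring opening of 18 gives vinylketene 19, which adds [2+2] to the ynol ether to give cyclobutenone 20; a second, reversible 4π opening funnels material into dienylketene 21, whose 6π electrocyclization and enolization of dienone 22 deliver the phenol. The closest known reaction type is the benzannulation of cyclobutenones with alkoxy- and silyloxyalkynes, and the less usual element is the 3-silyloxycyclobutenone as the four-carbon partner, which is where the risk sits. Ring B is closed by the thermal disrotatory 6π electrocyclization (C5'–C6'), after the cycloaddition has made C6'–C1' and C2'–C3'. No stereocentre survives, since the quaternary carbon of 20 becomes aromatic C3'. The step needs regiocontrol in the [2+2] event, and polarization of the alkyne by its methoxy oxygen secures it: the electrophilic ketene carbon bonds to the benzofuranyl-bearing carbon, so that OH, benzofuranyl, OMe and prenyl follow one another around the ring. The methyl ether offers no β-hydrogen for retro-ene loss of the alkyne, and the free C6' hydroxyl is para, not ortho, to the prenyl group, so no chroman can form.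

**Step 9**
Reactants: 23 3-methoxy-4-(3-methylbut-2-enyl)-2-[3-methyl-6-(triisopropylsilyloxy)benzofuran-2-yl]-5-(triisopropylsilyloxy)phenol
Product: 24 glycybenzofuran
Conditions: TBAF (2.2 equiv), AcOH (2.2 equiv), THF, 0 °C
Reagents that add atoms: none
Why: Fluoride-mediated cleavage of both aryl silyl ethers (desilylation), buffered with acetic acid so that the electron-rich triphenol is not held as a phenoxide and the prenyl group ortho to the new C4' hydroxyl is not exposed to strong acid.

**Compound list**

1 | 3-chloro-7-hydroxy-4-methylcoumarin | Cc1c(Cl)c(=O)oc2cc(O)ccc12 | starting material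
2 | (E)-2-chloro-3-(2,4-dihydroxyphenyl)but-2-enoic acid, sodium salt in the flask, drawn as the acid | C/C(c1ccc(O)cc1O)=C(Cl)/C(=O)O | intermediate (not isolated)
3 | 6-hydroxy-3-methylbenzofuran-2-carboxylic acid | Cc1c(C(=O)O)oc2cc(O)ccc12 | intermediate
4 | triisopropylsilyl 3-methyl-6-(triisopropylsilyloxy)benzofuran-2-carboxylate | Cc1c(C(=O)O[Si](C(C)C)(C(C)C)C(C)C)oc2cc(O[Si](C(C)C)(C(C)C)C(C)C)ccc12 | intermediate (not isolated)
5 | 3-methyl-6-(triisopropylsilyloxy)benzofuran-2-carboxylic acid | Cc1c(C(=O)O)oc2cc(O[Si](C(C)C)(C(C)C)C(C)C)ccc12 | intermediate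
6 | 2-iodo-3-methyl-6-(triisopropylsilyloxy)benzofuran | Cc1c(I)oc2cc(O[Si](C(C)C)(C(C)C)C(C)C)ccc12 | intermediate
7 | 2-chloro-1,1-dimethoxyethane | COC(CCl)OC | starting material
8 | lithium methoxyacetylide | [Li]C#COC | intermediate (not isolated)
9 | methoxyethynylzinc chloride | COC#C[Zn]Cl | intermediate (not isolated)
10 | 2-(methoxyethynyl)-3-methyl-6-(triisopropylsilyloxy)benzofuran | COC#Cc1oc2cc(O[Si](C(C)C)(C(C)C)C(C)C)ccc2c1C | intermediate
11 | 5-methylhex-4-enoic acid | CC(C)=CCCC(=O)O | starting material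
12 | ethoxyacetylene | CCOC#C | starting material
13 | 5-methylhex-4-enoyl chloride | CC(C)=CCCC(=O)Cl | intermediate (not isolated)
14 | 5-methylhexa-1,4-dien-1-one, the prenyl-substituted ketene | CC(C)=CCC=C=O | intermediate (not isolated)
15 | racemic 3-ethoxy-4-(3-methylbut-2-enyl)cyclobut-2-en-1-one | CCOC1=CC(=O)C1CC=C(C)C | intermediate
16 | 2-(3-methylbut-2-enyl)cyclobutane-1,3-dione | CC(C)=CCC1C(=O)CC1=O | intermediate (not isolated)
17 | 3-hydroxy-2-(3-methylbut-2-enyl)cyclobut-2-en-1-one | CC(C)=CCC1=C(O)CC1=O | intermediate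
18 | 2-(3-methylbut-2-enyl)-3-(triisopropylsilyloxy)cyclobut-2-en-1-one | CC(C)=CCC1=C(O[Si](C(C)C)(C(C)C)C(C)C)CC1=O | intermediate
19 | 2-(3-methylbut-2-enyl)-3-(triisopropylsilyloxy)buta-1,3-dien-1-one | CC(C)=CCC(=C=O)C(=C)O[Si](C(C)C)(C(C)C)C(C)C | intermediate (not isolated)
20 | racemic 3-methoxy-4-(3-methylbut-2-enyl)-2-[3-methyl-6-(triisopropylsilyloxy)benzofuran-2-yl]-4-[1-(triisopropylsilyloxy)vinyl]cyclobut-2-en-1-one | COC1=C(c2oc3cc(O[Si](C(C)C)(C(C)C)C(C)C)ccc3c2C)C(=O)C1(CC=C(C)C)C(=C)O[Si](C(C)C)(C(C)C)C(C)C | intermediate (not isolated)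
21 | (3E)-3-methoxy-4-(3-methylbut-2-enyl)-2-[3-methyl-6-(triisopropylsilyloxy)benzofuran-2-yl]-5-(triisopropylsilyloxy)hexa-1,3,5-trien-1-one, ketene-bearing carbon and silyloxyvinyl group on the same side | O=C=C(c1oc2cc(O[Si](C(C)C)(C(C)C)C(C)C)ccc2c1C)/C(OC)=C(/CC=C(C)C)C(=C)O[Si](C(C)C)(C(C)C)C(C)C | intermediate (not isolated)
22 | 3-methoxy-4-(3-methylbut-2-enyl)-2-[3-methyl-6-(triisopropylsilyloxy)benzofuran-2-yl]-5-(triisopropylsilyloxy)cyclohexa-2,4-dien-1-one | COC1=C(c2oc3cc(O[Si](C(C)C)(C(C)C)C(C)C)ccc3c2C)C(=O)CC(O[Si](C(C)C)(C(C)C)C(C)C)=C1CC=C(C)C | intermediate (not isolated)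
23 | 3-methoxy-4-(3-methylbut-2-enyl)-2-[3-methyl-6-(triisopropylsilyloxy)benzofuran-2-yl]-5-(triisopropylsilyloxy)phenol (4',6-bis-O-triisopropylsilyl glycybenzofuran) | COc1c(CC=C(C)C)c(O[Si](C(C)C)(C(C)C)C(C)C)cc(O)c1-c1oc2cc(O[Si](C(C)C)(C(C)C)C(C)C)ccc2c1C | intermediate
24 | glycybenzofuran, 4-(6-hydroxy-3-methylbenzofuran-2-yl)-5-methoxy-6-(3-methylbut-2-enyl)benzene-1,3-diol | COc1c(CC=C(C)C)c(O)cc(O)c1-c1oc2cc(O)ccc2c1C | target

**Step count.** Total: 9 steps. Longest linear sequence: 6 steps (steps 1, 2, 3, 4, 8, 9); the cyclobutenone branch is steps 5, 6, 7.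

**Steps most likely to fail**

1. Step 8. The vinylketene released from 18 may be consumed by self-condensation or silyl loss before the hindered, arene-conjugated ynol ether intercepts it, and the ynol ether may decompose at the temperature needed. The fallback takes the aryl–aryl bond out of the annulation; it sets out from 18 (with 8 and 6) and comes back at 23.
   - Protonation of 8 (NH4Cl) would give methoxyacetylene F1, handled as a cold toluene solution.
   - Heating 18 with this unhindered ketenophile should give 3-methoxy-4-(3-methylbut-2-enyl)-5-(triisopropylsilyloxy)phenol F2.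
   - MOMCl and i-Pr2NEt would give triisopropyl[3-methoxy-5-(methoxymethoxy)-2-(3-methylbut-2-enyl)phenoxy]silane F3.
   - Directed ortho-lithiation (n-BuLi, THF, 0 °C) between OMe and OMOM would give [2-methoxy-6-(methoxymethoxy)-3-(3-methylbut-2-enyl)-4-(triisopropylsilyloxy)phenyl]lithium F4.
   - ZnCl2 would convert it into [2-methoxy-6-(methoxymethoxy)-3-(3-methylbut-2-enyl)-4-(triisopropylsilyloxy)phenyl]zinc chloride F5.
   - Negishi coupling with 6 (Pd2(dba)3, SPhos, THF, 50 °C) would give 2-[2-methoxy-6-(methoxymethoxy)-3-(3-methylbut-2-enyl)-4-(triisopropylsilyloxy)phenyl]-3-methyl-6-(triisopropylsilyloxy)benzofuran F6.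
   - ZnBr2 and n-PrSH (CH2Cl2, 0 °C) would remove the acetal and return 23.

2. Step 4. Formation and transmetalation of the alkoxyacetylide may be incomplete, the amine may protonate the reagent during coupling, and the acid-labile ynol ether may hydrate on isolation. The fallback makes the triple bond by elimination instead of coupling; it sets out from 6 and comes back at 10.
   - Iodine–magnesium exchange (i-PrMgCl·LiCl, THF, −20 °C) would give [3-methyl-6-(triisopropylsilyloxy)benzofuran-2-yl]magnesium chloride F7.
   - Acylation with N,2-dimethoxy-N-methylacetamide would give 2-methoxy-1-[3-methyl-6-(triisopropylsilyloxy)benzofuran-2-yl]ethanone F8.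
   - LiN(SiMe3)2 (THF, −78 °C) would give the chelated lithium (Z)-2-methoxy-1-[3-methyl-6-(triisopropylsilyloxy)benzofuran-2-yl]ethenolate F9.
   - PhNTf2 would trap it as (Z)-2-methoxy-1-[3-methyl-6-(triisopropylsilyloxy)benzofuran-2-yl]vinyl trifluoromethanesulfonate F10.
   - Anti-elimination with KOt-Bu (THF, −78 °C) would give 10.

3. Step 3. Iodination of the silyloxy-activated benzene ring or loss of the silyl ether under hot iodine and phosphate may compete with decarboxylation. The fallback brings iodine in by deprotonation at C2 instead of ipso-substitution; it sets out from 3 and comes back at 6.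
   - Protodecarboxylation (Cu2O, 1,10-phenanthroline, NMP/quinoline, 170 °C) would give 3-methylbenzofuran-6-ol F11.
   - TIPSCl and imidazole would give triisopropyl[(3-methylbenzofuran-6-yl)oxy]silane F12.
   - n-BuLi (THF, −78 °C) would give [3-methyl-6-(triisopropylsilyloxy)benzofuran-2-yl]lithium F13.
   - Quenching with I2 would give 6.

**Further compounds**

F1 | step 8 | methoxyacetylene | COC#C
F2 | step 8 | 3-methoxy-4-(3-methylbut-2-enyl)-5-(triisopropylsilyloxy)phenol | COc1cc(O)cc(O[Si](C(C)C)(C(C)C)C(C)C)c1CC=C(C)C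
F3 | step 8 | triisopropyl[3-methoxy-5-(methoxymethoxy)-2-(3-methylbut-2-enyl)phenoxy]silane | COCOc1cc(OC)c(CC=C(C)C)c(O[Si](C(C)C)(C(C)C)C(C)C)c1
F4 | step 8 | [2-methoxy-6-(methoxymethoxy)-3-(3-methylbut-2-enyl)-4-(triisopropylsilyloxy)phenyl]lithium | COCOc1cc(O[Si](C(C)C)(C(C)C)C(C)C)c(CC=C(C)C)c(OC)c1[Li]
F5 | step 8 | [2-methoxy-6-(methoxymethoxy)-3-(3-methylbut-2-enyl)-4-(triisopropylsilyloxy)phenyl]zinc chloride | COCOc1cc(O[Si](C(C)C)(C(C)C)C(C)C)c(CC=C(C)C)c(OC)c1[Zn]Cl
F6 | step 8 | 2-[2-methoxy-6-(methoxymethoxy)-3-(3-methylbut-2-enyl)-4-(triisopropylsilyloxy)phenyl]-3-methyl-6-(triisopropylsilyloxy)benzofuran | COCOc1cc(O[Si](C(C)C)(C(C)C)C(C)C)c(CC=C(C)C)c(OC)c1-c1oc2cc(O[Si](C(C)C)(C(C)C)C(C)C)ccc2c1C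
F7 | step 4 | [3-methyl-6-(triisopropylsilyloxy)benzofuran-2-yl]magnesium chloride | Cc1c([Mg]Cl)oc2cc(O[Si](C(C)C)(C(C)C)C(C)C)ccc12
F8 | step 4 | 2-methoxy-1-[3-methyl-6-(triisopropylsilyloxy)benzofuran-2-yl]ethanone | COCC(=O)c1oc2cc(O[Si](C(C)C)(C(C)C)C(C)C)ccc2c1C
F9 | step 4 | lithium (Z)-2-methoxy-1-[3-methyl-6-(triisopropylsilyloxy)benzofuran-2-yl]ethenolate | CO/C=C(\O[Li])c1oc2cc(O[Si](C(C)C)(C(C)C)C(C)C)ccc2c1C
F10 | step 4 | (Z)-2-methoxy-1-[3-methyl-6-(triisopropylsilyloxy)benzofuran-2-yl]vinyl trifluoromethanesulfonate | CO/C=C(\OS(=O)(=O)C(F)(F)F)c1oc2cc(O[Si](C(C)C)(C(C)C)C(C)C)ccc2c1C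
F11 | step 3 | 3-methylbenzofuran-6-ol | Cc1coc2cc(O)ccc12
F12 | step 3 | triisopropyl[(3-methylbenzofuran-6-yl)oxy]silane | Cc1coc2cc(O[Si](C(C)C)(C(C)C)C(C)C)ccc12
F13 | step 3 | [3-methyl-6-(triisopropylsilyloxy)benzofuran-2-yl]lithium | Cc1c([Li])oc2cc(O[Si](C(C)C)(C(C)C)C(C)C)ccc12
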